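Should a flask of 0.19 M electrophile with 1.20 equiv of nucleophile stop at 25 min (midnight) or stand until 80 min (winter), and how much target does the wait buy? The charges stay the same; the time is the decision.

| flask | electrophile | nucleophile | gas | remark | time |
|---|---|---|---|---|---|
| birch | 0.095 M | 1.2 equiv | 67 mM (held) | run made earlier |  |
| ash | 0.14 M | 1.2 equiv | 67 mM (held) | run made earlier |  |
| midnight | 0.19 M | 1.20 equiv | 67 mM (held) |  | 25 min |
| winter | 0.19 M | 1.20 equiv | 67 mM (held) |  | 80 min |

| run | time / min | target / % | isomer of the product / % | electrophile / % | over-reaction product / % |
|---|---|---|---|---|---|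
| birch | 2.50 | 37.8 | 4.3 | 55.9 | 0 |
| birch | 5.00 | 47.0 | 7.5 | 46.2 | 1.2 |
| birch | 8.00 | 45.9 | 14.3 | 41.7 | 2.3 |
| birch | 15.0 | 47.5 | 18.7 | 31.7 | 2.2 |
| birch | 30.0 | 53.7 | 19.4 | 24.2 | 1.9 |
| ash | 2.50 | 42.6 | 5.2 | 51.0 | 0.8 |
| ash | 5.00 | 46.1 | 10.0 | 40.8 | 0 |
| ash | 8.00 | 47.1 | 15.0 | 36.7 | 0.8 |
| ash | 15.0 | 49.9 | 18.2 | 30.8 | 1.8 |
| ash | 30.0 | 53.2 | 21.2 | 22.3 | 2.6 |

(scatter of a reading: 1 percentage point)

- the analysis behind the earlier runs scatters by 1 percentage point, standard deviation
- at the start none of the gas is in solution

- which of these there is most of at the end, counted by the electrophile in it, midnight (isomer of the product / electrophile / target / over-reaction product)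
- which of these there is most of at the end, counted by the electrophile in it, winter (isomer of the product / electrophile / target / over-reaction product)
- amount of the one of these that there is most of at the end, in percent of the electrophile charged, midnight
- amount of the one of these that there is most of at the end, in percent of the electrophile charged, winter

At 30.0 min, c(electrophile) in percent differs between birch and ash by 1.9 percentage points, against a scatter of 1 point. My reckoning therefore pools the two runs and assumes that their percentages carry over to midnight and winter. It replaces the slow end of the curve by one mean pseudo-first-order decay. Its measure is the tail half-life 35.2 min, the time in which that mean rate from 15.0 min to 30.0 min cuts pooled c(electrophile) by a factor of two. This puts electrophile at 25.7% at 25 min and 8.68% at 80 min.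

The error of that mean can be checked. The same reckoning from 8.00 min to 15.0 min gives 21.4 min, which is shorter than the later value, so the curve is slowing. Stretching the tail half-life once more by the same ratio gives 12.8% at 80 min, more than the constant figure. With 72.5% of the pooled target and isomer at 30.0 min being target, my reckoning estimates the gain in target from the wait at 9.3 points to 12 points, an estimate that leaves over-reaction product out of the split.

The forecast names target at 53% for midnight and target at 62% for winter, expecting that “the slow tail continues, slowing as nucleophile depletes”.

    electrophile + nucleophile → acid set free + target (k = 3.60 L mol⁻¹ min⁻¹)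
    nucleophile + acid set free ⇌ protonated nucleophile, settled at all times (K = 20000 L mol⁻¹)
    acid set free + free base ⇌ salt of the base, settled at all times (K = 2900 L mol⁻¹)
    nucleophile + target → over-reaction product (k = 0.150 L mol⁻¹ min⁻¹)
    gas ⇌ free base, rate k5*(csat - [free base]) (kL = 0.0850 min⁻¹)
    target ⇌ isomer of the product (K = 0.400, k = 0.0820 min⁻¹)

Midnight gives target at 52.8% and winter target at 60.9%, so the wait brings 8.1 points, less than the reckoned 9.3 points. At the end of midnight, 2.39% of the charged nucleophile stands free, beside 0.0752 M of protonated nucleophile. Midnight's electrophile stands at 24.7% against the reckoned 25.7%. Carried from there over 55.0 min with the tail half-life 35.2 min, it comes to 8.36%, and winter holds 10.7%.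

The runs were generated by integration with made-up constants; noise was put on by code.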